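## The problem

Flavanone numbering is used for rings A–C (O1, C2–C4, C4a, C5–C8, C8a), primes for ring B, and C1''–C4'' for the backbone of the C8 substituent (C1'' benzylic CH2, C2'' methine bearing the prenyl group, C3'' methine bearing the methyl group, C4'' the CH2OH carbon).

- The target is a (2S)-chroman-4-one whose ring A is a fully oxygenated phloroglucinol unit. Ring B (4-hydroxy-2-methoxyphenyl) sits on C2, and a branched ten-carbon chain is attached through C1'' to C8.
- Because C8 and not C6 is alkylated, the two oxygens ortho to the C4 carbonyl (O1 and the C5 hydroxyl) must be told apart. This is the regiochemical core of the problem.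
- There are three stereocentres: C2 (S) and the vicinal pair C2'' (R) and C3'' (R). The pair is adjacent, so one centre can be bought and the other set next to it. C2 lies beyond C8, C8a and O1, receives no usable bias from the chain, and needs its own reagent control.
- Within the pair, prenyl and methyl are anti along the C1''–C4'' backbone. That relationship corresponds to a cis-2,3-disubstituted γ-lactone, so the convenient trans-selective alkylation of a β-methyl lactone would give the wrong diastereomer.
- C2 is fragile. Base opens O1–C2 to the 2'-hydroxychalcone and recloses it without memory, and the para-hydroxyl of ring B makes the benzylic C2–O1 bond ionisable under acid.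
- The trisubstituted prenyl alkene excludes hydrogenolysis and strong acid, since it would cyclise onto the neighbouring C7 phenol. The free phloroglucinol ring is easily oxidised.
- The feature that opens the chosen route: the C2–H bond is benzylic to an electron-rich ring, α to O1, and the sixth atom counted from C3 along C4, C4a, C8a and O1. A ring-B benzyl ether on O1 is therefore a latent C2, which a carbenoid at C3 can reach through a six-membered transition state.

## Retrosynthesis

**Last operation (22 ⇒ 21).** Only O–Si bonds are broken at the end. The target 22 is traced to flavanone 21, with triisopropylsilyl ethers on the C5, C7 and C4' oxygens and a tert-butyldimethylsilyl ether on C4''. Silicon is preferred to acetal or alkyl protection for three reasons. All four groups leave in one near-neutral fluoride treatment that tolerates the alkene and does not open O1–C2. Silyl ethers carry no C–H bond α to oxygen near C3. The bulky triisopropylsilyl group on the C5 oxygen resists transfer to a neighbouring enolate oxygen in the diazo-transfer step.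

**C2–C3 (21 ⇒ 20).** Ring C is opened at C2–C3, giving diazomethyl ketone 20, in which ring B hangs on O1 as a benzyl ether. Two neighbouring cuts were weighed:
- The O1–C2 cut (oxa-Michael closure of a chalcone) is the reverse of the racemisation pathway and is hard to make enantioselective on an unactivated chalcone.
- The C2–C1' cut (conjugate arylation of a chromone) is sound but moves ring B to the very end; it is held in reserve.

The C2–C3 cut removes the ring and the C2 stereocentre together. It also ties the C8/C6 question to a simple etherification. The forward reaction must prefer C–H insertion to attack at ether oxygen and must choose one of two diastereotopic benzylic hydrogens.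

**C3–N (20 ⇒ 18).** The diazo group is traced to the methyl group of aryl methyl ketone 18 by acyl activation and diazo transfer. C3 and C4 are thus present in the ring-A building block from the start. The alternative, acylating a diazoalkane with a doubly ortho-substituted aroyl chloride, would need a benzoate, its hydrolysis and an acid chloride beside four silyl ethers. The forward step needs only kinetic enolisation at the one enolisable position.

**C8–C1'' (18 ⇒ 16 + 9).** The chain is detached at the aryl–CH2 bond, giving aryl iodide 16 and primary alkyl iodide 9, joined through alkylzinc 17. A cut at C1''–C2'' would require an unstable trioxygenated benzylic electrophile or a later benzylic deoxygenation. Direct C-alkylation of the phloroglucinol nucleus with a β-branched primary halide has no regiocontrol or O/C control. The chosen cut gives two fragments of similar size. Fragment 9 carries both chain stereocentres, and 16 carries rings A and B with every oxygen already assigned. The coupling must be base-free and must work on an iodide with two ortho oxygen substituents.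

**O1–CH2 and the ring-A pattern (16 ⇒ 15 + 12; 15 ⇒ 14 ⇒ 13; 12 ⇒ 11 ⇒ 10).** The benzyl ether is cut at O1–CH2, giving iodophenol 15 and benzylic alcohol 12. Compound 12 is two steps from aldehyde 10. Compound 15 comes from the symmetrical acetophenone 13:
- Bis-silylation leaves exactly one hydroxyl free in 14, the one hydrogen-bonded to the acetyl group.
- Iodination ortho to that hydroxyl marks the future C8.
- The only free oxygen of 15 then lies between iodine and acetyl, so etherification with 12 places ring B on the future O1 unambiguously.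

This sequence is preferred to alkylating first and differentiating the hydroxyls afterwards, because 13 is symmetrical and the only selectivity demanded is between a ring position flanked by two bulky silyl ethers and one that is not.

**Side chain (9 ⇒ 8 ⇒ 7 ⇒ 6 ⇒ 4 ⇒ 1).** Iodide 9 comes from alcohol 8, the reduction product of imide 7. In 7 the C2''–prenyl bond is cut, leading to imide 6 and an allylic halide. The oxazolidinone auxiliary sets C2'' and overrides the adjacent C3'' centre. Compound 6 derives from silyloxy acid 4, the ring-opened form of (R)-β-methyl-γ-butyrolactone 1, which supplies C3''. Alkylating lactone 1 directly would be shorter but would put prenyl trans to methyl on the ring, the wrong relative configuration. Opening the ring first and alkylating the acyclic imide under auxiliary control avoids this at the cost of two steps.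

## Roads not taken

**Alternative 1:** The cut lies inside the chain. C3''–CH3 and C1''–C2'' are made together: a chiral copper catalyst adds a methyl group from a dialkylzinc to the β-carbon of butenolide A2, and the zinc enolate is trapped by ring-A aldehyde A3. The product is the trans-lactone A1, whose carbinol epimers are both usable because that oxygen is later removed.
- Merits: two C–C bonds and both chain stereocentres arise in one catalytic step from cheap achiral components, and the trans ring relationship of A1 maps correctly onto the target.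
- Weak points: the lactone carbonyl carbon of A1 must become the CH2 of the prenyl group, and lactol olefination gives a chain one carbon short, so a homologation is needed. The benzylic carbinol must be deoxygenated on an acetal-protected phloroglucinol, where acid threatens the protecting groups and hydrogenolysis must precede the alkene. A3 is electron-rich and doubly ortho-substituted, a poor partner for a zinc enolate. Ring C and C2 remain untouched, and the acetal protection would offer doubly activated C–H bonds to any carbenoid, pushing the end game toward a reversible chalcone cyclisation.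
- Comparison: for the chain alone this road is shorter and catalytic where the chosen plan uses a stoichiometric auxiliary over steps 2–4. Against that, the chosen plan introduces prenyl intact, delivers C1'' at the oxidation level needed for coupling, needs no deoxygenation, and has a dedicated stereodefining step for C2.

**Alternative 2:** The cut goes through ring A. Heating cyclobutenone A5 with the side-chain ynol silyl ether A6 gives a vinylketene, which adds to the alkyne. Ring opening and six-electron closure then form C8a–C8 and C6–C7 and re-form C8a–C4a, giving phenol A4 with a free hydroxyl at C8a, a silyl ether at C7 and an ethyl ether at C5.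
- Merits: the three ring-A oxygens emerge differentiated by construction and the chain is placed on C8 with certainty. That is better than the sterically steered silylation and iodination of steps 8–9, and it avoids the hindered coupling of step 11.
- Weak points: A6 has to be made from a chain ester by ynolate homologation and O-silylation. The thermal step runs beside a prenyl alkene that can intercept the vinylketene. A4 has no C4 carbon, so a hindered ring must still be acylated. The C5 ethyl ether needs a boron halide at the end, beside the C2' methyl ether, the alkene and an epimerisable C2. C2 itself is unsolved.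
- Comparison: regiochemical certainty favours this road. The chosen plan sets against it a ring-A block (13) that already holds C3 and C4, fluoride-only deprotection, and a shorter overall count.

**Alternative 3:** The cut is O1–C8a. A palladium catalyst with a bulky biarylphosphine and carbonate base joins the C2 hydroxyl of the anti-1,3-diol bromide A8 to C8a, closing ring C as the 2,4-cis flavan-4-ol A7.
- Merits: C2 is set beforehand by well-understood carbonyl chemistry and carried through a closure that does not touch it. In security of configuration this is better than an insertion whose selectivity rests on a catalyst acting on a very reactive carbenoid. The bromine position fixes the regiochemistry.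
- Weak points: the C8a bromide sits in a hexasubstituted arene between the chain and the carbinol arm, so oxidative addition is slow. Secondary benzylic alkoxides on palladium lose β-hydride, and the electron-rich C2 carbinol ionises easily. The C4 hydroxyl must be oxidised afterwards, at which point the epimerisable flavanone appears anyway. The acetal groups need acid beside the prenyl group and the acid-labile C2–O1 bond. A8 needs a hexasubstituted bromo aldehyde, an asymmetric aldol and a directed reduction.
- Comparison: this road is safer for C2 and no worse for regiochemistry. The chosen plan answers with roughly half the steps, the correct oxidation level at C4 throughout, silyl-only protection, and a chromone arylation held in reserve if the catalyst control at C2 disappoints.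

Key step: step 13

Assumption: lactone 1 is taken as a catalogue compound. The tert-leucinate catalyst, accessible in either mirror-image form, is used as the one that delivers the (2S) sense of the insertion.

## Route

Step 1
Reactants: 1 (R)-4-methyldihydrofuran-2(3H)-one [(R)-β-methyl-γ-butyrolactone]
Product: 4 (R)-4-[(tert-butyldimethylsilyl)oxy]-3-methylbutanoic acid, via potassium (R)-4-hydroxy-3-methylbutanoate 2 (not isolated), via bis-silylated hydroxy acid 3 (not isolated)
Conditions: KOH (1.0 equiv), MeOH/H2O, rt, evaporate; TBSCl (2.3 equiv), imidazole, DMF, rt; K2CO3, MeOH/THF/H2O, rt; work-up at pH 4–5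
Reagents that add atoms: potassium hydroxide, [K+].[OH-]; tert-butyldimethylsilyl chloride (TBSCl), CC(C)(C)[Si](C)(C)Cl
Why: Saponification of the γ-lactone, silylation of both oxygens and selective cleavage of the much more labile silyl ester by carbonate is a standard way to a silyloxy acid that cannot relactonise. C3'' is β to the carboxyl group, not enolisable, and is carried through unchanged.

Step 2
Reactants: 4 (R)-4-[(tert-butyldimethylsilyl)oxy]-3-methylbutanoic acid
Product: 6 (S)-4-benzyl-3-[(R)-4-[(tert-butyldimethylsilyl)oxy]-3-methylbutanoyl]oxazolidin-2-one, via mixed pivalic anhydride 5 (not isolated)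
Conditions: t-BuCOCl, Et3N, THF, −20 °C; then (S)-4-benzyloxazolidin-2-one, LiCl, −20 °C to rt
Reagents that add atoms: (S)-4-benzyloxazolidin-2-one, O=C1N[C@@H](Cc2ccccc2)CO1
Why: Mixed-anhydride N-acylation of an oxazolidinone under LiCl/Et3N activation is the routine entry to imides for Evans alkylation. The nucleophile attacks the less hindered, non-pivaloyl carbonyl.

Step 3
Reactants: 6 (S)-4-benzyl-3-[(R)-4-[(tert-butyldimethylsilyl)oxy]-3-methylbutanoyl]oxazolidin-2-one
Product: 7 (S)-4-benzyl-3-[(2S,3R)-4-[(tert-butyldimethylsilyl)oxy]-3-methyl-2-(3-methylbut-2-en-1-yl)butanoyl]oxazolidin-2-one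
Conditions: NaN(SiMe3)2, THF, −78 °C; prenyl bromide, −78 to −40 °C
Reagents that add atoms: 1-bromo-3-methylbut-2-ene (prenyl bromide), CC(C)=CCBr
Why: Evans asymmetric alkylation: the chelated Z sodium enolate is alkylated by the allylic bromide on the face away from the benzyl group of the (S)-auxiliary. This sets C2'' so that, with H to the rear, C1'', prenyl and C3'' run clockwise, as in the target. The auxiliary overrides the weak bias of the β-methyl centre, so the anti C2''/C3'' relationship that a lactone alkylation cannot give is obtained.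

Step 4
Reactants: 7 (S)-4-benzyl-3-[(2S,3R)-4-[(tert-butyldimethylsilyl)oxy]-3-methyl-2-(3-methylbut-2-en-1-yl)butanoyl]oxazolidin-2-one
Product: 8 (2S,3R)-4-[(tert-butyldimethylsilyl)oxy]-3-methyl-2-(3-methylbut-2-en-1-yl)butan-1-ol
Conditions: LiBH4, MeOH (1 equiv), Et2O, 0 °C
Reagents that add atoms: none
Why: Reductive removal of the auxiliary with lithium borohydride attacks the exocyclic imide carbonyl and gives the primary alcohol. The silyl ether and alkene are inert, and C2'' is never α to a free aldehyde.

Step 5
Reactants: 8 (2S,3R)-4-[(tert-butyldimethylsilyl)oxy]-3-methyl-2-(3-methylbut-2-en-1-yl)butan-1-ol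
Product: 9 tert-butyl{[(2R,3S)-3-(iodomethyl)-2,6-dimethylhept-5-en-1-yl]oxy}dimethylsilane
Conditions: I2, PPh3, imidazole, CH2Cl2, 0 °C to rt
Reagents that add atoms: iodine, II
Why: Appel-type iodination is an SN2 displacement at the primary carbon under neutral conditions, compatible with the silyl ether and the trisubstituted alkene. Neither stereocentre is touched.

Step 6
Reactants: 10 4-hydroxy-2-methoxybenzaldehyde
Product: 11 2-methoxy-4-[(triisopropylsilyl)oxy]benzaldehyde
Conditions: TIPSCl, imidazole, DMF, rt
Reagents that add atoms: triisopropylsilyl chloride (TIPSCl), CC(C)[Si](Cl)(C(C)C)C(C)C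
Why: Imidazole-mediated silylation of an unhindered, acidic phenol. The bulky silyl group is chosen to survive the later enolate and organozinc steps.

Step 7
Reactants: 11 2-methoxy-4-[(triisopropylsilyl)oxy]benzaldehyde
Product: 12 {2-methoxy-4-[(triisopropylsilyl)oxy]phenyl}methanol
Conditions: NaBH4, THF/MeOH, 0 °C
Reagents that add atoms: none
Why: Borohydride reduction of an aryl aldehyde. The aryl silyl ether tolerates the brief, cold, weakly basic conditions.

Step 8
Reactants: 13 1-(2,4,6-trihydroxyphenyl)ethan-1-one (2,4,6-trihydroxyacetophenone)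
Product: 14 1-{2-hydroxy-4,6-bis[(triisopropylsilyl)oxy]phenyl}ethan-1-one
Conditions: TIPSCl (2.2 equiv), imidazole, DMF, 0 °C to rt
Reagents that add atoms: triisopropylsilyl chloride (TIPSCl), CC(C)[Si](Cl)(C(C)C)C(C)C
Why: The para hydroxyl and one of the two equivalent ortho hydroxyls are silylated. The remaining one is locked in a hydrogen bond to the acetyl carbonyl and shielded, so the reaction stops at the bis-ether, the usual behaviour of this acetophenone. Symmetry means no regiochemical question arises.

Step 9
Reactants: 14 1-{2-hydroxy-4,6-bis[(triisopropylsilyl)oxy]phenyl}ethan-1-one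
Product: 15 1-{2-hydroxy-3-iodo-4,6-bis[(triisopropylsilyl)oxy]phenyl}ethan-1-one
Conditions: N-iodosuccinimide (1.0 equiv), MeCN, 0 °C, dark
Reagents that add atoms: N-iodosuccinimide, O=C1CCC(=O)N1I
Why: Electrophilic aromatic iodination: both open positions are electronically activated, but C5 is buried between two triisopropylsilyloxy groups, whereas C3 has the small free hydroxyl as one neighbour, so iodine should enter at C3. One equivalent at low temperature limits di-iodination.

Step 10
Reactants: 15 1-{2-hydroxy-3-iodo-4,6-bis[(triisopropylsilyl)oxy]phenyl}ethan-1-one; 12 {2-methoxy-4-[(triisopropylsilyl)oxy]phenyl}methanol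
Product: 16 1-[3-iodo-2-({2-methoxy-4-[(triisopropylsilyl)oxy]phenyl}methoxy)-4,6-bis[(triisopropylsilyl)oxy]phenyl]ethan-1-one
Conditions: PPh3, DIAD, THF, 0 °C to rt
Reagents that add atoms: none
Why: Mitsunobu etherification of an acidic, hydrogen-bonded phenol with an activated benzylic alcohol runs under neutral conditions. It avoids the labile electron-rich benzyl halide and keeps base away from the aryl silyl ethers. The only free oxygen lies between iodine and acetyl, so ring B is fixed on the future O1.

Step 11
Reactants: 9 tert-butyl{[(2R,3S)-3-(iodomethyl)-2,6-dimethylhept-5-en-1-yl]oxy}dimethylsilane; 16 1-[3-iodo-2-({2-methoxy-4-[(triisopropylsilyl)oxy]phenyl}methoxy)-4,6-bis[(triisopropylsilyl)oxy]phenyl]ethan-1-one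
Product: 18 1-{3-[(2R,3R)-4-[(tert-butyldimethylsilyl)oxy]-3-methyl-2-(3-methylbut-2-en-1-yl)butyl]-2-({2-methoxy-4-[(triisopropylsilyl)oxy]phenyl}methoxy)-4,6-bis[(triisopropylsilyl)oxy]phenyl}ethan-1-one, via alkylzinc iodide 17 (not isolated)
Conditions: 9 (1.5 equiv), Zn dust (activated with BrCH2CH2Br and Me3SiCl), LiCl, THF, 40 °C; then 16, Pd(OAc)2 (5 mol %), SPhos (10 mol %), THF, 50 °C
Reagents that add atoms: none
Why: Negishi sp3–sp2 coupling: zinc inserts into the primary C–I bond, and palladium with a bulky dialkylbiarylphosphine couples primary alkylzinc halides with di-ortho-substituted aryl iodides faster than β-hydride elimination. The ketone, silyl ethers, benzyl ether and alkene are inert to the organozinc, and no base is present. The metal sits on C1'', so C2'' and C3'' keep their configuration; the descriptor at C2'' changes from S to R only because the priorities change.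

Step 12
Reactants: 18 1-{3-[(2R,3R)-4-[(tert-butyldimethylsilyl)oxy]-3-methyl-2-(3-methylbut-2-en-1-yl)butyl]-2-({2-methoxy-4-[(triisopropylsilyl)oxy]phenyl}methoxy)-4,6-bis[(triisopropylsilyl)oxy]phenyl}ethan-1-one
Product: 20 1-{3-[(2R,3R)-4-[(tert-butyldimethylsilyl)oxy]-3-methyl-2-(3-methylbut-2-en-1-yl)butyl]-2-({2-methoxy-4-[(triisopropylsilyl)oxy]phenyl}methoxy)-4,6-bis[(triisopropylsilyl)oxy]phenyl}-2-diazoethan-1-one, via trifluoroacetyl ketone 19 (not isolated)
Conditions: LiN(SiMe3)2, THF, −78 °C; CF3CO2CH2CF3, −78 °C; aq NH4Cl; then MsN3, Et3N, H2O (1 equiv), MeCN, rt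
Reagents that add atoms: methanesulfonyl azide, CS(=O)(=O)N=[N+]=[N-]
Why: Detrifluoroacetylative (Regitz-type) diazo transfer: the kinetic enolate of the only enolisable position is trifluoroacetylated, and the resulting 1,3-dicarbonyl compound takes the diazo group from the sulfonyl azide and loses the trifluoroacetyl group as the acyl sulfonamide. The low temperature and the bulk of the triisopropylsilyl group suppress silyl transfer from the C5 oxygen to the enolate oxygen, and the buffered work-up spares the acid-labile benzyl ether.

Step 13
Reactants: 20 1-{3-[(2R,3R)-4-[(tert-butyldimethylsilyl)oxy]-3-methyl-2-(3-methylbut-2-en-1-yl)butyl]-2-({2-methoxy-4-[(triisopropylsilyl)oxy]phenyl}methoxy)-4,6-bis[(triisopropylsilyl)oxy]phenyl}-2-diazoethan-1-one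
Product: 21 (2S)-8-[(2R,3R)-4-[(tert-butyldimethylsilyl)oxy]-3-methyl-2-(3-methylbut-2-en-1-yl)butyl]-2-{2-methoxy-4-[(triisopropylsilyl)oxy]phenyl}-5,7-bis[(triisopropylsilyl)oxy]-2,3-dihydro-4H-chromen-4-one
Conditions: Rh2(PTTL)4 (dirhodium tetrakis[N-phthaloyl-tert-leucinate], 1 mol %; whichever enantiomer gives the 2S flavanone), toluene, 0 °C, slow addition of 20
Reagents that add atoms: none
Why: The divalent-rhodium carboxylate dimer expels N2 from 20 and gives an electrophilic carbenoid at C3; hydride-like transfer from the O1–CH2 group, concerted with C–C bond formation through a six-membered chair-like transition state, forms C2–C3. The closest known reaction type is the enantioselective dirhodium-carboxylate-catalysed intramolecular C–H insertion of ortho-alkoxyaryl diazoketones to chroman-4-ones, and of ortho-benzyloxyaryl diazo esters to 2-aryl dihydrobenzofurans. Ring C closes by this 1,6 C–H insertion, a six-membered ring formed through one C–C bond while O1–C2 and C3–C4 are already in place and are never broken. C2 is set by the catalyst: the phthalimido walls of the tert-leucinate ligands distinguish the two diastereotopic benzylic hydrogens, and the remote C2''/C3'' centres exert no bias. The step must beat oxonium-ylide formation at O1 followed by a [1,2]-benzyl shift (Stevens) to a benzofuranone. The substrate helps, because O1 is an aryl ether oxygen conjugated with the C4 carbonyl and flanked by the C8 chain, hence a poor nucleophile, while the C2–H bonds are activated by O1 and by the oxygenated ring B. The silyl ethers offer no C–H bond α to oxygen, the C5 silyloxy group is too hindered to form an ylide, and the prenyl alkene is out of reach for cyclopropanation. Slow addition keeps carbene dimerisation down.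

Step 14
Reactants: 21 (2S)-8-[(2R,3R)-4-[(tert-butyldimethylsilyl)oxy]-3-methyl-2-(3-methylbut-2-en-1-yl)butyl]-2-{2-methoxy-4-[(triisopropylsilyl)oxy]phenyl}-5,7-bis[(triisopropylsilyl)oxy]-2,3-dihydro-4H-chromen-4-one
Product: 22 (2S)-5,7-dihydroxy-2-(4-hydroxy-2-methoxyphenyl)-8-[(2R,3R)-4-hydroxy-3-methyl-2-(3-methylbut-2-en-1-yl)butyl]-2,3-dihydro-4H-chromen-4-one (CNP0081318.1)
Conditions: Bu4NF, AcOH (1:1, excess), THF, 0 °C to rt
Reagents that add atoms: none
Why: Fluoride-mediated desilylation should remove the three aryl triisopropylsilyl ethers quickly and the primary tert-butyldimethylsilyl ether more slowly. Acetic acid keeps the liberated phenols protonated, so the retro-oxa-Michael opening to the chalcone, and with it epimerisation at C2, is suppressed. The alkene and the C2–O1 bond are not exposed to strong acid.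

## Compound list

1 | (R)-4-methyldihydrofuran-2(3H)-one | O=C1C[C@@H](C)CO1 | starting material
2 | potassium (R)-4-hydroxy-3-methylbutanoate | [K+].[O-]C(=O)C[C@@H](C)CO | intermediate
3 | tert-butyldimethylsilyl (R)-4-[(tert-butyldimethylsilyl)oxy]-3-methylbutanoate | CC(C)(C)[Si](C)(C)OC(=O)C[C@@H](C)CO[Si](C)(C)C(C)(C)C | intermediate
4 | (R)-4-[(tert-butyldimethylsilyl)oxy]-3-methylbutanoic acid | OC(=O)C[C@@H](C)CO[Si](C)(C)C(C)(C)C | intermediate
5 | (R)-4-[(tert-butyldimethylsilyl)oxy]-3-methylbutanoic pivalic anhydride | CC(C)(C)C(=O)OC(=O)C[C@@H](C)CO[Si](C)(C)C(C)(C)C | intermediate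
6 | (S)-4-benzyl-3-[(R)-4-[(tert-butyldimethylsilyl)oxy]-3-methylbutanoyl]oxazolidin-2-one | O=C1OC[C@H](Cc2ccccc2)N1C(=O)C[C@@H](C)CO[Si](C)(C)C(C)(C)C | intermediate
7 | (S)-4-benzyl-3-[(2S,3R)-4-[(tert-butyldimethylsilyl)oxy]-3-methyl-2-(3-methylbut-2-en-1-yl)butanoyl]oxazolidin-2-one | O=C1OC[C@H](Cc2ccccc2)N1C(=O)[C@@H](CC=C(C)C)[C@@H](C)CO[Si](C)(C)C(C)(C)C | intermediate
8 | (2S,3R)-4-[(tert-butyldimethylsilyl)oxy]-3-methyl-2-(3-methylbut-2-en-1-yl)butan-1-ol | OC[C@@H](CC=C(C)C)[C@@H](C)CO[Si](C)(C)C(C)(C)C | intermediate
9 | tert-butyl{[(2R,3S)-3-(iodomethyl)-2,6-dimethylhept-5-en-1-yl]oxy}dimethylsilane | IC[C@@H](CC=C(C)C)[C@@H](C)CO[Si](C)(C)C(C)(C)C | intermediate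
10 | 4-hydroxy-2-methoxybenzaldehyde | COc1cc(O)ccc1C=O | starting material
11 | 2-methoxy-4-[(triisopropylsilyl)oxy]benzaldehyde | COc1cc(O[Si](C(C)C)(C(C)C)C(C)C)ccc1C=O | intermediate
12 | {2-methoxy-4-[(triisopropylsilyl)oxy]phenyl}methanol | COc1cc(O[Si](C(C)C)(C(C)C)C(C)C)ccc1CO | intermediate
13 | 1-(2,4,6-trihydroxyphenyl)ethan-1-one | CC(=O)c1c(O)cc(O)cc1O | starting material
14 | 1-{2-hydroxy-4,6-bis[(triisopropylsilyl)oxy]phenyl}ethan-1-one | CC(=O)c1c(O)cc(O[Si](C(C)C)(C(C)C)C(C)C)cc1O[Si](C(C)C)(C(C)C)C(C)C | intermediate
15 | 1-{2-hydroxy-3-iodo-4,6-bis[(triisopropylsilyl)oxy]phenyl}ethan-1-one | CC(=O)c1c(O)c(I)c(O[Si](C(C)C)(C(C)C)C(C)C)cc1O[Si](C(C)C)(C(C)C)C(C)C | intermediate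
16 | 1-[3-iodo-2-({2-methoxy-4-[(triisopropylsilyl)oxy]phenyl}methoxy)-4,6-bis[(triisopropylsilyl)oxy]phenyl]ethan-1-one | CC(=O)c1c(OCc2ccc(O[Si](C(C)C)(C(C)C)C(C)C)cc2OC)c(I)c(O[Si](C(C)C)(C(C)C)C(C)C)cc1O[Si](C(C)C)(C(C)C)C(C)C | intermediate
17 | {(2S,3R)-4-[(tert-butyldimethylsilyl)oxy]-3-methyl-2-(3-methylbut-2-en-1-yl)butyl}zinc iodide | I[Zn]C[C@@H](CC=C(C)C)[C@@H](C)CO[Si](C)(C)C(C)(C)C | intermediate
18 | 1-{3-[(2R,3R)-4-[(tert-butyldimethylsilyl)oxy]-3-methyl-2-(3-methylbut-2-en-1-yl)butyl]-2-({2-methoxy-4-[(triisopropylsilyl)oxy]phenyl}methoxy)-4,6-bis[(triisopropylsilyl)oxy]phenyl}ethan-1-one | CC(=O)c1c(OCc2ccc(O[Si](C(C)C)(C(C)C)C(C)C)cc2OC)c(C[C@@H](CC=C(C)C)[C@@H](C)CO[Si](C)(C)C(C)(C)C)c(O[Si](C(C)C)(C(C)C)C(C)C)cc1O[Si](C(C)C)(C(C)C)C(C)C | intermediate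
19 | 1-{3-[(2R,3R)-4-[(tert-butyldimethylsilyl)oxy]-3-methyl-2-(3-methylbut-2-en-1-yl)butyl]-2-({2-methoxy-4-[(triisopropylsilyl)oxy]phenyl}methoxy)-4,6-bis[(triisopropylsilyl)oxy]phenyl}-4,4,4-trifluorobutane-1,3-dione | O=C(CC(=O)C(F)(F)F)c1c(OCc2ccc(O[Si](C(C)C)(C(C)C)C(C)C)cc2OC)c(C[C@@H](CC=C(C)C)[C@@H](C)CO[Si](C)(C)C(C)(C)C)c(O[Si](C(C)C)(C(C)C)C(C)C)cc1O[Si](C(C)C)(C(C)C)C(C)C | intermediate
20 | 1-{3-[(2R,3R)-4-[(tert-butyldimethylsilyl)oxy]-3-methyl-2-(3-methylbut-2-en-1-yl)butyl]-2-({2-methoxy-4-[(triisopropylsilyl)oxy]phenyl}methoxy)-4,6-bis[(triisopropylsilyl)oxy]phenyl}-2-diazoethan-1-one | [N-]=[N+]=CC(=O)c1c(OCc2ccc(O[Si](C(C)C)(C(C)C)C(C)C)cc2OC)c(C[C@@H](CC=C(C)C)[C@@H](C)CO[Si](C)(C)C(C)(C)C)c(O[Si](C(C)C)(C(C)C)C(C)C)cc1O[Si](C(C)C)(C(C)C)C(C)C | intermediate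
21 | (2S)-8-[(2R,3R)-4-[(tert-butyldimethylsilyl)oxy]-3-methyl-2-(3-methylbut-2-en-1-yl)butyl]-2-{2-methoxy-4-[(triisopropylsilyl)oxy]phenyl}-5,7-bis[(triisopropylsilyl)oxy]-2,3-dihydro-4H-chromen-4-one | COc1cc(O[Si](C(C)C)(C(C)C)C(C)C)ccc1[C@@H]1CC(=O)c2c(O[Si](C(C)C)(C(C)C)C(C)C)cc(O[Si](C(C)C)(C(C)C)C(C)C)c(C[C@@H](CC=C(C)C)[C@@H](C)CO[Si](C)(C)C(C)(C)C)c2O1 | intermediate
22 | (2S)-5,7-dihydroxy-2-(4-hydroxy-2-methoxyphenyl)-8-[(2R,3R)-4-hydroxy-3-methyl-2-(3-methylbut-2-en-1-yl)butyl]-2,3-dihydro-4H-chromen-4-one | COc1cc(O)ccc1[C@@H]1CC(=O)c2c(O)cc(O)c(C[C@@H](CC=C(C)C)[C@@H](C)CO)c2O1 | target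

## Step count and risks

Total: 14 steps. Longest linear sequence: 9 steps (1 → 4 → 6 → 7 → 8 → 9 → 18 → 20 → 21 → 22; steps 1–5 and 11–14). The ring-A branch has 7 steps to the target (steps 8–14) and the ring-B branch contributes 2 steps (6–7).

**Step 13 (key step).** Two processes are most likely to go wrong.
- The carbenoid may be captured by the lone pair of O1, forming an oxonium ylide that undergoes a [1,2]-benzyl shift instead of insertion.
- The discrimination between the two diastereotopic benzylic hydrogens may be weak, because an acceptor-only carbenoid reacts through an early transition state.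

Fallback, setting out from 18 and returning at 21:
- Oxidative cleavage of the electron-rich benzyl ether of 18 with DDQ in wet CH2Cl2 should return aldehyde 11 and the chelated phenol, the 2-hydroxy aryl methyl ketone F1.
- Condensation with N,N-dimethylformamide dimethyl acetal gives the enaminone F2.
- F2 cyclises on silica gel or with a trace of acid to the 8-alkyl-5,7-bis(silyloxy)chromone F3.
- Ring B is then added at C2 by a rhodium-catalysed asymmetric 1,4-addition (for example [RhCl(C2H4)2]2 with a chiral diene or bisphosphine, aqueous base, dioxane) of the arylboronic acid F5, giving 21.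
- F5 is made from commercial 4-bromo-3-methoxyphenol through its triisopropylsilyl ether F4 by bromine–lithium exchange and borylation.

This replaces the C2–C3 closure by a C2–C1' bond formation of known type and sets C2 by ligand control.

**Step 11.** Transmetalation and reductive elimination may be slow at an aryl iodide flanked by a benzyloxy and a triisopropylsilyloxy group, which would let β-hydride elimination and protodeiodination take over. Fallback, setting out from 9 and 16 and returning at 18: iodine–lithium exchange on 9 (t-BuLi, Et2O, −78 °C) and capture with 9-methoxy-9-borabicyclo[3.3.1]nonane gives the lithium alkyl(methoxy)borinate F6. F6 is coupled with 16 by PdCl2(dppf) and aqueous K3PO4 in DMF/THF (B-alkyl Suzuki–Miyaura coupling). The nucleophile is then made without zinc insertion and transmetalates from a boron ate complex, a pathway less sensitive to ortho substitution.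

**Step 9.** Iodination may occur at C5 instead of C3, or go on to the di-iodide, if the steric shielding by the two silyl ethers is weaker than expected. Fallback, setting out from 13 and returning at 15: 13 is iodinated first (N-iodosuccinimide, 1 equiv, MeCN, −20 °C), where the two open positions are equivalent by symmetry, giving 1-(2,4,6-trihydroxy-3-iodophenyl)ethan-1-one F7. Bis-silylation as in step 8 then leaves free the chelated hydroxyl that is additionally shielded by iodine, which is 15.

**Step 10.** Displacement of the alkoxyphosphonium ion by a hindered, strongly hydrogen-bonded phenol may be slow, with ionisation and self-condensation of the electron-rich benzylic alcohol competing. Fallback, setting out from 12 and 15 and returning at 16: 12 is converted (CBr4, PPh3, CH2Cl2, −20 °C) into the benzylic bromide 1-(bromomethyl)-2-methoxy-4-[(triisopropylsilyl)oxy]benzene F8. F8 is used at once to alkylate the potassium phenoxide of 15 (K2CO3, acetone, rt), an SN2 etherification instead of a redox condensation.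

## Further compounds

F1 | step 13 | 1-{3-[(2R,3R)-4-[(tert-butyldimethylsilyl)oxy]-3-methyl-2-(3-methylbut-2-en-1-yl)butyl]-2-hydroxy-4,6-bis[(triisopropylsilyl)oxy]phenyl}ethan-1-one | CC(=O)c1c(O)c(C[C@@H](CC=C(C)C)[C@@H](C)CO[Si](C)(C)C(C)(C)C)c(O[Si](C(C)C)(C(C)C)C(C)C)cc1O[Si](C(C)C)(C(C)C)C(C)C
F2 | step 13 | (E)-1-{3-[(2R,3R)-4-[(tert-butyldimethylsilyl)oxy]-3-methyl-2-(3-methylbut-2-en-1-yl)butyl]-2-hydroxy-4,6-bis[(triisopropylsilyl)oxy]phenyl}-3-(dimethylamino)prop-2-en-1-one | CN(C)/C=C/C(=O)c1c(O)c(C[C@@H](CC=C(C)C)[C@@H](C)CO[Si](C)(C)C(C)(C)C)c(O[Si](C(C)C)(C(C)C)C(C)C)cc1O[Si](C(C)C)(C(C)C)C(C)C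
F3 | step 13 | 8-[(2R,3R)-4-[(tert-butyldimethylsilyl)oxy]-3-methyl-2-(3-methylbut-2-en-1-yl)butyl]-5,7-bis[(triisopropylsilyl)oxy]-4H-chromen-4-one | O=c1ccoc2c(C[C@@H](CC=C(C)C)[C@@H](C)CO[Si](C)(C)C(C)(C)C)c(O[Si](C(C)C)(C(C)C)C(C)C)cc(O[Si](C(C)C)(C(C)C)C(C)C)c12
F4 | step 13 | (4-bromo-3-methoxyphenoxy)triisopropylsilane | COc1cc(O[Si](C(C)C)(C(C)C)C(C)C)ccc1Br
F5 | step 13 | {2-methoxy-4-[(triisopropylsilyl)oxy]phenyl}boronic acid | COc1cc(O[Si](C(C)C)(C(C)C)C(C)C)ccc1B(O)O
F6 | step 11 | lithium 9-{(2S,3R)-4-[(tert-butyldimethylsilyl)oxy]-3-methyl-2-(3-methylbut-2-en-1-yl)butyl}-9-methoxy-9-boranuidabicyclo[3.3.1]nonane | [Li+].CO[B-]1(C[C@@H](CC=C(C)C)[C@@H](C)CO[Si](C)(C)C(C)(C)C)C2CCCC1CCC2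
F7 | step 9 | 1-(2,4,6-trihydroxy-3-iodophenyl)ethan-1-one | CC(=O)c1c(O)cc(O)c(I)c1O
F8 | step 10 | 1-(bromomethyl)-2-methoxy-4-[(triisopropylsilyl)oxy]benzene | COc1cc(O[Si](C(C)C)(C(C)C)C(C)C)ccc1CBr
A1 | alternative 1 | (3S,4R)-3-{hydroxy[2,4,6-tris(methoxymethoxy)phenyl]methyl}-4-methyldihydrofuran-2(3H)-one (trans, carbinol epimers) | OC(c1c(OCOC)cc(OCOC)cc1OCOC)[C@H]1C(=O)OC[C@@H]1C
A2 | alternative 1 | furan-2(5H)-one | O=C1C=CCO1
A3 | alternative 1 | 2,4,6-tris(methoxymethoxy)benzaldehyde | O=Cc1c(OCOC)cc(OCOC)cc1OCOC
A4 | alternative 2 | 2-[(2R,3R)-4-[(tert-butyldimethylsilyl)oxy]-3-methyl-2-(3-methylbut-2-en-1-yl)butyl]-5-ethoxy-3-[(triisopropylsilyl)oxy]phenol | Oc1cc(OCC)cc(O[Si](C(C)C)(C(C)C)C(C)C)c1C[C@@H](CC=C(C)C)[C@@H](C)CO[Si](C)(C)C(C)(C)C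
A5 | alternative 2 | 3-ethoxycyclobut-2-en-1-one | CCOC1=CC(=O)C1
A6 | alternative 2 | tert-butyl({(2R,3R)-2-methyl-3-(3-methylbut-2-en-1-yl)-6-[(triisopropylsilyl)oxy]hex-5-yn-1-yl}oxy)dimethylsilane | CC(C)[Si](C(C)C)(C(C)C)OC#CC[C@@H](CC=C(C)C)[C@@H](C)CO[Si](C)(C)C(C)(C)C
A7 | alternative 3 | (2S,4S)-8-[(2R,3R)-4-[(tert-butyldimethylsilyl)oxy]-3-methyl-2-(3-methylbut-2-en-1-yl)butyl]-2-[2-methoxy-4-(methoxymethoxy)phenyl]-5,7-bis(methoxymethoxy)-3,4-dihydro-2H-chromen-4-ol | COc1cc(OCOC)ccc1[C@@H]1C[C@H](O)c2c(OCOC)cc(OCOC)c(C[C@@H](CC=C(C)C)[C@@H](C)CO[Si](C)(C)C(C)(C)C)c2O1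
A8 | alternative 3 | (1S,3S)-1-{2-bromo-3-[(2R,3R)-4-[(tert-butyldimethylsilyl)oxy]-3-methyl-2-(3-methylbut-2-en-1-yl)butyl]-4,6-bis(methoxymethoxy)phenyl}-3-[2-methoxy-4-(methoxymethoxy)phenyl]propane-1,3-diol | COc1cc(OCOC)ccc1[C@@H](O)C[C@H](O)c1c(OCOC)cc(OCOC)c(C[C@@H](CC=C(C)C)[C@@H](C)CO[Si](C)(C)C(C)(C)C)c1Br
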